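The numbers in the tables come from a simulation on assumed constants; noise was put on by code.

4 flasks carry one question each, and one further question asks for their order; all hold the same charge, and what is asked of each is its tetra adduct.

| flask | substrate | reagent | remark | time |
|---|---|---|---|---|
| spring | 2.0 × 10⁻⁴ M | 1 mM | run made earlier |  |
| summer | 2.0 × 10⁻⁴ M | 0.50 mM | run made earlier |  |
| noon | 2.0 × 10⁻⁴ M | 2 mM | run made earlier |  |
| Sunday's | 2.0 × 10⁻⁴ M | 1.00 mM | one stirred flow tank at steady state, fed with the mixture as stated, mean residence time 4.0 min |  |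
| Wednesday's | 2.0 × 10⁻⁴ M | 1.00 mM | a closed flask charged with all of it at once and left for 4.0 min | 4.0 min |
| Tuesday's | 2.0 × 10⁻⁴ M (fed, over 3.20 min) | 1.00 mM | all but substrate at the start; substrate goes in evenly over 3.20 min, the run ends at 4.0 min | 4.0 min |
| Thursday's | 2.0 × 10⁻⁴ M | 1.00 mM | one stirred flow tank at steady state, fed with the mixture as stated, mean residence time 20.0 min |  |

| run | time / min | tetra adduct / % | substrate / % |
|---|---|---|---|
| spring | 0.417 | 0 | 4.2 |
| spring | 0.833 | 0.5 | 0 |
| spring | 1.33 | 5.0 | 0.4 |
| spring | 1.50 | 6.3 | 0.1 |
| spring | 2.00 | 9.7 | 0 |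
| spring | 2.50 | 13.4 | 0 |
| summer | 0.417 | 0 | 24.3 |
| summer | 0.833 | 0 | 8.6 |
| summer | 1.33 | 0.8 | 2.5 |
| summer | 1.50 | 0.4 | 2.1 |
| summer | 2.00 | 1.4 | 0.3 |
| summer | 2.50 | 1.6 | 0.1 |
| noon | 0.200 | 0.8 | 4.0 |
| noon | 0.333 | 0.5 | 1.0 |
| noon | 0.500 | 3.1 | 0 |
| noon | 0.833 | 9.1 | 0.1 |
| noon | 1.33 | 18.8 | 0.5 |
| noon | 2.50 | 38.1 | 0.6 |

(standard deviation of a reading: 0.5 percentage points)

- the stated concentrations are those of everything mixed, before any reaction; amounts are the same in each set-up
- the numbers in the tables scatter by 0.5 percentage points (one standard deviation)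
- the feed brings no volume worth counting
- the earlier runs were made in a closed, stirred flask

- order of the set-ups by the amount of tetra adduct at the outlet or at the end, in percent of the substrate put in, highest first (Sunday's / Wednesday's / Tuesday's / Thursday's)
- amount of tetra adduct at the outlet or at the end, in percent of the substrate put in, Sunday's
- amount of tetra adduct at the outlet or at the end, in percent of the substrate put in, Wednesday's
- amount of tetra adduct at the outlet or at the end, in percent of the substrate put in, Tuesday's
- amount of tetra adduct at the outlet or at the end, in percent of the substrate put in, Thursday's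

I count turnovers. In the spring run the substrate is down to 0 % by 0.833 min, yet tetra adduct climbs slowly and late. So I treat the flask as a delay followed by one slow pseudo-first-order step. The turnover count N is that step's pace times the time a substrate spends past the delay.

Spring pace: 0.0791 min⁻¹

Delay, from the line through the same readings: 0.634 min

In a closed flask the share is one minus exp(−N).

Wednesday's: N = 0.266, share 23.4 %

In Tuesday's flask the mean substrate is younger by half the dosing time, and even the last portion stays longer than the delay:

Tuesday's: 13.0 %

A tank gives exp(−delay/τ) times N/(1+N), with N the pace times τ: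

Sunday's: 20.5 %

Thursday's, first pass: 59.4 %

That last link is weak. I count 4 reagents in each tetra adduct and one in every other substrate. The spring window then holds c_reagent 0.745 mM, but by this count Thursday's tank holds less, 0.444 mM. So I reforge the pace from the noon run, whose tetra adduct rises furthest. It gives 0.230 min⁻¹ at 1.66 mM, which is a pace per 1.00 mM of free reagent of 0.139 min⁻¹.

Thursday's: N = 1.23, share 53.5 %

The forecast says Thursday's > Wednesday's > Sunday's > Tuesday's, with 18.5 %, 23 %, 17 % and 51 % for Sunday's, Wednesday's, Tuesday's and Thursday's, on the ground of “first order in the reagent left”. My order is the same, but my Tuesday's figure is lower than its 17 %.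

The flasks give Thursday's > Wednesday's > Sunday's > Tuesday's: 20.5 %, 24.8 %, 14.0 % and 53.0 %, in the same sequence as the forecast's figures.

    substrate + reagent → mono adduct (k = 140 L mol⁻¹ s⁻¹)
    reagent + mono adduct → double product (k = 2.50 L mol⁻¹ s⁻¹)
    reagent + triple product → tetra adduct (k = 85.0 L mol⁻¹ s⁻¹)
    reagent + double product → triple product (k = 25.0 L mol⁻¹ s⁻¹)

Now take Tuesday's flask read at 15 min instead. Its reagent falls from 74.0 % of its charge at 3.20 min to 41.2 % at 15.0 min, so I take the middle of these as its mean. The pace 0.139 min⁻¹ then gives N = 1.02 and a share of 63.9 %. That neighbouring flask holds 62.8 % of tetra adduct.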